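Everything rests on building ring D, the benzo ring of the apigenin half, last and onto a finished 2-aryl-4-pyranone (ring E). Ring D is a 1,3-dioxygenated benzene (O on C5 and C7, bare C–H at C6 and C8), which is what a vinylketene and a terminal siloxyalkyne assemble. One operation (Wolff rearrangement, ketene–alkyne [2+2] cycloaddition, four-electron opening, six-electron closure onto C4a=C8a of ring E) makes C8–C8a, C5–C6, C7–C8 and C4a–C5. The precursor is a 6-diazoacetyl-4-pyranone whose 2-aryl group is already bound through oxygen to C8 of acacetin. Both acacetin phenols are benzylated, because a free 5-hydroxyl could trap the ketene.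

Key step: step 7

Assumption: (triisopropylsilyloxy)ethyne is entered as a known, distillable stock reagent (O-silylation of lithium ethynolate with iPr3SiOTf), and its preparation is not counted.
Numbering: flavone numbers are used for the apigenin half. Ring E is O1, C2, C3, C4, C4a, C8a, and ring D is C4a, C5, C6, C7, C8, C8a. The target has no stereocentre.

Step 1
Reactants: 1 acacetin; 2 benzyl bromide
Product: 3 7-(benzyloxy)-5-hydroxy-2-(4-methoxyphenyl)-4H-chromen-4-one
Conditions: 2 (1.05 equiv), K2CO3, acetone, reflux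
Reagents that add atoms: none
Why: Williamson ether synthesis in which only the acidic, unchelated 7-hydroxyl is ionised and alkylated, while the 5-hydroxyl stays locked in its hydrogen bond to the C4 carbonyl.

Step 2
Reactants: 3 7-(benzyloxy)-5-hydroxy-2-(4-methoxyphenyl)-4H-chromen-4-one
Product: 5 7-(benzyloxy)-5,8-dihydroxy-2-(4-methoxyphenyl)-4H-chromen-4-one, via aryl sulfate 4 (not isolated)
Conditions: K2S2O8, aq KOH, pyridine, 15–20 °C; acidify (HCl), filter off unchanged 3; aq HCl, 90 °C, Ar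
Reagents that add atoms: potassium peroxodisulfate, [K+].[K+].[O-]S(=O)(=O)OOS(=O)(=O)[O-]
Why: Elbs persulfate oxidation: the 5-phenoxide attacks peroxodisulfate through its only free para position, C8, which is the standard way from 5-hydroxy-7-alkoxyflavones to the 5,8-diols, and hot dilute acid then cleaves the O–S bond of 4 without touching the benzyl ether.

Step 3
Reactants: 6 1-(4-fluorophenyl)butane-1,3-dione; 7 diethyl oxalate
Product: 9 ethyl 6-(4-fluorophenyl)-4-oxo-4H-pyran-2-carboxylate, via triketo ester 8 (not isolated)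
Conditions: NaOEt (2.2 equiv), EtOH, 0 → 50 °C; then conc. HCl, EtOH, reflux
Reagents that add atoms: none
Why: Claisen condensation of the diketone at its terminal methyl group with the non-enolisable oxalate (acylation at the central carbon reverts under ethoxide, the terminal adduct is held as a bis-enolate), then acid-catalysed cyclodehydration of the 1,3,5-tricarbonyl chain, a classical entry to 6-aryl-4-pyranone-2-carboxylates.

Step 4
Reactants: 5 7-(benzyloxy)-5,8-dihydroxy-2-(4-methoxyphenyl)-4H-chromen-4-one; 9 ethyl 6-(4-fluorophenyl)-4-oxo-4H-pyran-2-carboxylate; 2 benzyl bromide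
Product: 11 ethyl 6-(4-{[5,7-bis(benzyloxy)-2-(4-methoxyphenyl)-4-oxo-4H-chromen-8-yl]oxy}phenyl)-4-oxo-4H-pyran-2-carboxylate, via 5-hydroxy diaryl ether 10 (not isolated)
Conditions: Cs2CO3 (3 equiv), degassed DMAc, Ar, 120 °C; then 2 (1.3 equiv), 60 °C
Reagents that add atoms: none
Why: Nucleophilic aromatic substitution by addition–elimination, known for the related 4'-fluoroflavones: fluorine is para to the β-carbon of the pyranone enone so the Meisenheimer charge reaches the ring carbonyl oxygen, O8 is the only phenoxide not conjugated with and chelated to a carbonyl, and the leftover 5-phenoxide is then capped by Williamson benzylation in the same flask.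

Step 5
Reactants: 11 ethyl 6-(4-{[5,7-bis(benzyloxy)-2-(4-methoxyphenyl)-4-oxo-4H-chromen-8-yl]oxy}phenyl)-4-oxo-4H-pyran-2-carboxylate
Product: 12 6-(4-{[5,7-bis(benzyloxy)-2-(4-methoxyphenyl)-4-oxo-4H-chromen-8-yl]oxy}phenyl)-4-oxo-4H-pyran-2-carboxylic acid
Conditions: LiOH (1.5 equiv), THF/H2O, 0 °C; 1 M HCl to pH 2
Reagents that add atoms: lithium hydroxide, [Li+].[OH-]
Why: Ester saponification by acyl–oxygen cleavage, fast at 0 °C because the pyranone makes this ester very electrophilic, and the acidic work-up recloses any pyranone that hydroxide may have opened.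

Step 6
Reactants: 12 6-(4-{[5,7-bis(benzyloxy)-2-(4-methoxyphenyl)-4-oxo-4H-chromen-8-yl]oxy}phenyl)-4-oxo-4H-pyran-2-carboxylic acid
Product: 14 5,7-bis(benzyloxy)-8-{4-[6-(diazoacetyl)-4-oxo-4H-pyran-2-yl]phenoxy}-2-(4-methoxyphenyl)-4H-chromen-4-one, via acid chloride 13 (not isolated)
Conditions: Me2C=C(Cl)NMe2 (1.1 equiv), CH2Cl2, 0 °C → rt; then CH2N2 (3 equiv) in Et2O, –10 → 0 °C, excess purged with N2
Reagents that add atoms: diazomethane, C=[N+]=[N-]; 1-chloro-N,N,2-trimethylprop-1-en-1-amine, CC(C)=C(Cl)N(C)C (chlorine of 13 only)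
Why: Acylation of diazomethane by an acid chloride (first stage of the Arndt–Eistert sequence), the chloride being made under neutral conditions with the α-chloroenamine so that neither the basic flavone carbonyl nor the acid-sensitive 5-benzyl ether is disturbed, and a second equivalent of diazomethane removes the HCl.

Step 7
Reactants: 14 5,7-bis(benzyloxy)-8-{4-[6-(diazoacetyl)-4-oxo-4H-pyran-2-yl]phenoxy}-2-(4-methoxyphenyl)-4H-chromen-4-one; 15 (triisopropylsilyloxy)ethyne
Product: 20 5,7-bis(benzyloxy)-8-(4-{5-hydroxy-4-oxo-7-[(triisopropylsilyl)oxy]-4H-chromen-2-yl}phenoxy)-2-(4-methoxyphenyl)-4H-chromen-4-one, via pyranonylketene 16 (not isolated), via cyclobutenone 17 (not isolated), via dienylketene 18 (not isolated), via cyclohexadienone 19 (not isolated)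
Conditions: 15 (3 equiv), dry degassed ClCH2CH2Cl (0.02 M), 440 nm LEDs, 20 °C until N2 evolution stops; then reflux (83 °C)
Reagents that add atoms: none
Why: Proposed new method: light above 400 nm, absorbed by the diazo ketone but by neither the flavone nor the pyranone, expels N2 and the pyranonyl group shifts from the acyl carbon to the diazo carbon (Wolff rearrangement, new bond C8–C8a), so the diazo carbon becomes C8 and the acyl carbon, now the central carbon of ketene 16, becomes C5. The electron-rich unsubstituted carbon of 15 attacks that ketene carbon and the [2+2] cycloaddition gives 17 (C5–C6 and C7–C8), which on warming opens reversibly by four-electron conrotation with loss of the C5–C8 bond to 18. Ring D, six-membered, closes by disrotatory six-electron electrocyclization of 18 onto the C4a=C8a bond of ring E (C4a–C5), and in 19 the C4a hydrogen lies between two carbonyl groups, so enolisation to the hydrogen-bonded C5 phenol is immediate and irreversible. The closest known reaction type is the Danheiser benzannulation in its diazo ketone form with siloxyalkynes, established for alkenyl, aryl and five-membered heteroaryl arms but not for a 4-pyranone, whose weak cyclic conjugation should cost less to interrupt than that of benzene or thiophene. Two selectivities are needed: the meta O,O pattern follows from the polarity of 15 (oxygen-bearing carbon to C8, CH to C5), and the site of closure is unambiguous because C8a has only C4a and the ring oxygen as ring neighbours. No stereocentre survives (those of 17 and 19 are transient and racemic), and with both phenols of 14 benzylated nothing in the substrate can add to ketene 16.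

Step 8
Reactants: 20 5,7-bis(benzyloxy)-8-(4-{5-hydroxy-4-oxo-7-[(triisopropylsilyl)oxy]-4H-chromen-2-yl}phenoxy)-2-(4-methoxyphenyl)-4H-chromen-4-one
Product: 21 5,7-bis(benzyloxy)-8-[4-(5,7-dihydroxy-4-oxo-4H-chromen-2-yl)phenoxy]-2-(4-methoxyphenyl)-4H-chromen-4-one
Conditions: Bu4NF, AcOH (1.1 equiv each), THF, 0 °C
Reagents that add atoms: none
Why: Fluoride-mediated cleavage of an aryl silyl ether driven by Si–F bond formation, buffered with acetic acid so that benzyl ethers, flavone rings and the diaryl ether see no strong base.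

Step 9
Reactants: 21 5,7-bis(benzyloxy)-8-[4-(5,7-dihydroxy-4-oxo-4H-chromen-2-yl)phenoxy]-2-(4-methoxyphenyl)-4H-chromen-4-one
Product: 22 8-[4-(5,7-dihydroxy-4-oxo-4H-chromen-2-yl)phenoxy]-5,7-dihydroxy-2-(4-methoxyphenyl)-4H-chromen-4-one (CNP0295851.0)
Conditions: H2 (1 atm), Pd/C, THF/MeOH, rt
Reagents that add atoms: none
Why: Catalytic hydrogenolysis of the two aryl benzyl ethers, a standard last step in flavone synthesis that at one atmosphere leaves the C2=C3 bonds, the diaryl ether and the methyl ether intact.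

Compound list
1 | acacetin, 5,7-dihydroxy-2-(4-methoxyphenyl)-4H-chromen-4-one | COc1ccc(-c2cc(=O)c3c(O)cc(O)cc3o2)cc1 | starting material
2 | benzyl bromide | BrCc1ccccc1 | starting material
3 | 7-(benzyloxy)-5-hydroxy-2-(4-methoxyphenyl)-4H-chromen-4-one | COc1ccc(-c2cc(=O)c3c(O)cc(OCc4ccccc4)cc3o2)cc1 | intermediate
4 | potassium 7-(benzyloxy)-5-hydroxy-2-(4-methoxyphenyl)-4-oxo-4H-chromen-8-yl sulfate | COc1ccc(-c2cc(=O)c3c(O)cc(OCc4ccccc4)c(OS(=O)(=O)[O-])c3o2)cc1.[K+] | intermediate
5 | 7-(benzyloxy)-5,8-dihydroxy-2-(4-methoxyphenyl)-4H-chromen-4-one | COc1ccc(-c2cc(=O)c3c(O)cc(OCc4ccccc4)c(O)c3o2)cc1 | intermediate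
6 | 1-(4-fluorophenyl)butane-1,3-dione | CC(=O)CC(=O)c1ccc(F)cc1 | starting material
7 | diethyl oxalate | CCOC(=O)C(=O)OCC | starting material
8 | ethyl 6-(4-fluorophenyl)-2,4,6-trioxohexanoate (present as its sodium enolate) | CCOC(=O)C(=O)CC(=O)CC(=O)c1ccc(F)cc1 | intermediate
9 | ethyl 6-(4-fluorophenyl)-4-oxo-4H-pyran-2-carboxylate | CCOC(=O)c1cc(=O)cc(-c2ccc(F)cc2)o1 | intermediate
10 | ethyl 6-(4-{[7-(benzyloxy)-5-hydroxy-2-(4-methoxyphenyl)-4-oxo-4H-chromen-8-yl]oxy}phenyl)-4-oxo-4H-pyran-2-carboxylate | CCOC(=O)c1cc(=O)cc(-c2ccc(Oc3c(OCc4ccccc4)cc(O)c4c(=O)cc(-c5ccc(OC)cc5)oc34)cc2)o1 | intermediate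
11 | ethyl 6-(4-{[5,7-bis(benzyloxy)-2-(4-methoxyphenyl)-4-oxo-4H-chromen-8-yl]oxy}phenyl)-4-oxo-4H-pyran-2-carboxylate | CCOC(=O)c1cc(=O)cc(-c2ccc(Oc3c(OCc4ccccc4)cc(OCc4ccccc4)c4c(=O)cc(-c5ccc(OC)cc5)oc34)cc2)o1 | intermediate
12 | 6-(4-{[5,7-bis(benzyloxy)-2-(4-methoxyphenyl)-4-oxo-4H-chromen-8-yl]oxy}phenyl)-4-oxo-4H-pyran-2-carboxylic acid | OC(=O)c1cc(=O)cc(-c2ccc(Oc3c(OCc4ccccc4)cc(OCc4ccccc4)c4c(=O)cc(-c5ccc(OC)cc5)oc34)cc2)o1 | intermediate
13 | 6-(4-{[5,7-bis(benzyloxy)-2-(4-methoxyphenyl)-4-oxo-4H-chromen-8-yl]oxy}phenyl)-4-oxo-4H-pyran-2-carbonyl chloride | ClC(=O)c1cc(=O)cc(-c2ccc(Oc3c(OCc4ccccc4)cc(OCc4ccccc4)c4c(=O)cc(-c5ccc(OC)cc5)oc34)cc2)o1 | intermediate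
14 | 5,7-bis(benzyloxy)-8-{4-[6-(diazoacetyl)-4-oxo-4H-pyran-2-yl]phenoxy}-2-(4-methoxyphenyl)-4H-chromen-4-one | [N-]=[N+]=CC(=O)c1cc(=O)cc(-c2ccc(Oc3c(OCc4ccccc4)cc(OCc4ccccc4)c4c(=O)cc(-c5ccc(OC)cc5)oc34)cc2)o1 | intermediate
15 | (triisopropylsilyloxy)ethyne | C#CO[Si](C(C)C)(C(C)C)C(C)C | starting material
16 | ketene with the CH=C=O group on the pyranone carbon that becomes C8a | O=C=Cc1cc(=O)cc(-c2ccc(Oc3c(OCc4ccccc4)cc(OCc4ccccc4)c4c(=O)cc(-c5ccc(OC)cc5)oc34)cc2)o1 | intermediate
17 | 4-(pyranonyl)-3-[(triisopropylsilyl)oxy]cyclobut-2-en-1-one (racemic at C4 of the four-membered ring) | O=C1C=C(O[Si](C(C)C)(C(C)C)C(C)C)C1c1cc(=O)cc(-c2ccc(Oc3c(OCc4ccccc4)cc(OCc4ccccc4)c4c(=O)cc(-c5ccc(OC)cc5)oc34)cc2)o1 | intermediate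
18 | dienylketene, ketenyl and pyranonyl groups cis across the C7=C8 bond | CC(C)[Si](C(C)C)(C(C)C)O/C(C=C=O)=C/c1cc(=O)cc(-c2ccc(Oc3c(OCc4ccccc4)cc(OCc4ccccc4)c4c(=O)cc(-c5ccc(OC)cc5)oc34)cc2)o1 | intermediate
19 | 4aH-chromene-4,5-dione tautomer of 20 (racemic at C4a) | O=C1C=C(O[Si](C(C)C)(C(C)C)C(C)C)C=C2OC(c3ccc(Oc4c(OCc5ccccc5)cc(OCc5ccccc5)c5c(=O)cc(-c6ccc(OC)cc6)oc45)cc3)=CC(=O)C12 | intermediate
20 | 5,7-bis(benzyloxy)-8-(4-{5-hydroxy-4-oxo-7-[(triisopropylsilyl)oxy]-4H-chromen-2-yl}phenoxy)-2-(4-methoxyphenyl)-4H-chromen-4-one | COc1ccc(-c2cc(=O)c3c(OCc4ccccc4)cc(OCc4ccccc4)c(Oc4ccc(-c5cc(=O)c6c(O)cc(O[Si](C(C)C)(C(C)C)C(C)C)cc6o5)cc4)c3o2)cc1 | intermediate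
21 | 5,7-bis(benzyloxy)-8-[4-(5,7-dihydroxy-4-oxo-4H-chromen-2-yl)phenoxy]-2-(4-methoxyphenyl)-4H-chromen-4-one | COc1ccc(-c2cc(=O)c3c(OCc4ccccc4)cc(OCc4ccccc4)c(Oc4ccc(-c5cc(=O)c6c(O)cc(O)cc6o5)cc4)c3o2)cc1 | intermediate
22 | 8-[4-(5,7-dihydroxy-4-oxo-4H-chromen-2-yl)phenoxy]-5,7-dihydroxy-2-(4-methoxyphenyl)-4H-chromen-4-one (CNP0295851.0) | COc1ccc(-c2cc(=O)c3c(O)cc(O)c(Oc4ccc(-c5cc(=O)c6c(O)cc(O)cc6o5)cc4)c3o2)cc1 | target

Total step count: 9. Longest linear sequence: 8 steps (1, 2, 4, 5, 6, 7, 8, 9, from acacetin). Step 3 is a one-step side branch.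

Steps most likely to fail

First, step 7.
- **Risk:** The ketene may be lost to dimerisation or to traces of water faster than the alkyne captures it. The cyclobutenone may stall because the closure has to interrupt the cyclic conjugation of the pyranone. Energy transfer from the flavone may also divert the excited diazo ketone into triplet carbene chemistry.
- **Fallback:** It uses classical flavone construction, sets out from 5 and comes back at 22. Phenol 5 is arylated at O8 with 4-fluorobenzaldehyde, a strongly activated fluoride (K2CO3, DMF, 100 °C, Ar), to give 4-{[7-(benzyloxy)-5-hydroxy-2-(4-methoxyphenyl)-4-oxo-4H-chromen-8-yl]oxy}benzaldehyde F1. Claisen–Schmidt condensation with commercial 1-[2,4-bis(benzyloxy)-6-hydroxyphenyl]ethanone (KOH, EtOH/THF, rt) should give the (E)-2'-hydroxychalcone F2. Oxidative cyclisation with catalytic I2 in DMSO at 120 °C should give the tri-O-benzyl biflavone F3, and partial loss of the benzyl group next to the carbonyl would be harmless. Hydrogenolysis under the conditions of step 9 then gives 22. No phenol protection at O5 is needed here because no ketene is involved.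

Second, step 4.
- **Risk:** Addition–elimination may be slow at a fluoride that is activated only through a vinylogous carbonyl. That leaves time for attack on the ester or the pyranone and for air oxidation of the hydroquinone-type dianion.
- **Fallback:** It sets out from 5 and 7 and comes back at 10. Commercial 1-(4-bromophenyl)butane-1,3-dione is taken with 7 through the conditions of step 3. This goes by way of ethyl 6-(4-bromophenyl)-2,4,6-trioxohexanoate F4 to ethyl 6-(4-bromophenyl)-4-oxo-4H-pyran-2-carboxylate F5. An Ullmann-type C–O coupling of 5 with F5 (CuI, N,N-dimethylglycine, Cs2CO3, dioxane, 100 °C, Ar) replaces the Meisenheimer pathway by a copper-mediated bond formation. That coupling pairs an electron-rich phenol with an electron-poor aryl bromide and does not depend on charge stabilisation by the pyranone. It should give 10, which is benzylated with 2 as in the second half of step 4 to reach 11.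

Third, step 2.
- **Risk:** Conversion may be low and the electron-rich flavone may be over-oxidised under persulfate, with losses during hydrolysis of the sulfate.
- **Fallback:** It sets out from 1 and comes back at 11. Exhaustive benzylation of 1 with 2 (K2CO3, DMF, 80 °C) gives 5,7-bis(benzyloxy)-2-(4-methoxyphenyl)-4H-chromen-4-one F6. Electrophilic iodination (NIS, cat. CF3CO2H, MeCN) is directed to C8 once O5 is alkylated and gives 5,7-bis(benzyloxy)-8-iodo-2-(4-methoxyphenyl)-4H-chromen-4-one F7. Miyaura borylation (PdCl2(dppf), B2pin2, KOAc, dioxane, 90 °C) gives the 8-pinacolboronate F8. Oxidation (NaBO3·4H2O, THF/H2O, rt) gives 5,7-bis(benzyloxy)-8-hydroxy-2-(4-methoxyphenyl)-4H-chromen-4-one F9. This is a single free phenol without hydroquinone character, and it displaces fluoride from 9 under the first half of step 4 to give 11 directly.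

Further compounds
F1 | step 7 | 4-{[7-(benzyloxy)-5-hydroxy-2-(4-methoxyphenyl)-4-oxo-4H-chromen-8-yl]oxy}benzaldehyde | O=Cc1ccc(Oc2c(OCc3ccccc3)cc(O)c3c(=O)cc(-c4ccc(OC)cc4)oc23)cc1
F2 | step 7 | (2E)-1-[2,4-bis(benzyloxy)-6-hydroxyphenyl]-3-(4-{[7-(benzyloxy)-5-hydroxy-2-(4-methoxyphenyl)-4-oxo-4H-chromen-8-yl]oxy}phenyl)prop-2-en-1-one | COc1ccc(-c2cc(=O)c3c(O)cc(OCc4ccccc4)c(Oc4ccc(/C=C/C(=O)c5c(O)cc(OCc6ccccc6)cc5OCc5ccccc5)cc4)c3o2)cc1
F3 | step 7 | 7-(benzyloxy)-8-{4-[5,7-bis(benzyloxy)-4-oxo-4H-chromen-2-yl]phenoxy}-5-hydroxy-2-(4-methoxyphenyl)-4H-chromen-4-one | COc1ccc(-c2cc(=O)c3c(O)cc(OCc4ccccc4)c(Oc4ccc(-c5cc(=O)c6c(OCc7ccccc7)cc(OCc7ccccc7)cc6o5)cc4)c3o2)cc1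
F4 | step 4 | ethyl 6-(4-bromophenyl)-2,4,6-trioxohexanoate | CCOC(=O)C(=O)CC(=O)CC(=O)c1ccc(Br)cc1
F5 | step 4 | ethyl 6-(4-bromophenyl)-4-oxo-4H-pyran-2-carboxylate | CCOC(=O)c1cc(=O)cc(-c2ccc(Br)cc2)o1
F6 | step 2 | 5,7-bis(benzyloxy)-2-(4-methoxyphenyl)-4H-chromen-4-one | COc1ccc(-c2cc(=O)c3c(OCc4ccccc4)cc(OCc4ccccc4)cc3o2)cc1
F7 | step 2 | 5,7-bis(benzyloxy)-8-iodo-2-(4-methoxyphenyl)-4H-chromen-4-one | COc1ccc(-c2cc(=O)c3c(OCc4ccccc4)cc(OCc4ccccc4)c(I)c3o2)cc1
F8 | step 2 | 5,7-bis(benzyloxy)-2-(4-methoxyphenyl)-8-(4,4,5,5-tetramethyl-1,3,2-dioxaborolan-2-yl)-4H-chromen-4-one | COc1ccc(-c2cc(=O)c3c(OCc4ccccc4)cc(OCc4ccccc4)c(B4OC(C)(C)C(C)(C)O4)c3o2)cc1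
F9 | step 2 | 5,7-bis(benzyloxy)-8-hydroxy-2-(4-methoxyphenyl)-4H-chromen-4-one | COc1ccc(-c2cc(=O)c3c(OCc4ccccc4)cc(OCc4ccccc4)c(O)c3o2)cc1
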